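With a small charge of D, [D] = 0.030 M in alpha, Q stands at 70.9 % at 6.00 d, higher than the 40.1 % of zeta with [D] = 0.12 M.

| flask | E | X | D | remark | time |
|---|---|---|---|---|---|
| beta | 0.12 M | 0.144 M | 0.060 M | run made earlier |  |
| alpha | 0.12 M | 0.144 M | 0.030 M | run made earlier |  |
| zeta | 0.12 M | 0.144 M | 0.12 M | run made earlier |  |
| amber | 0.12 M | 0.144 M | 0.0600 M | everything together at the start | 6.0 d |
| blue | 0.12 M | 0.144 M (fed, over 2.5 d) | 0.0600 M | all else is in the flask from the start; the feed brings no volume worth counting | 6.0 d |
| violet | 0.12 M (fed, over 2.5 d) | 0.144 M | 0.0600 M | all else is in the flask from the start; the feed brings no volume worth counting | 6.0 d |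

| run | time / d | Q / % | E / % |
|---|---|---|---|
| beta | 0.250 | 2.5 | 56.7 |
| beta | 0.625 | 10.5 | 37.2 |
| beta | 1.67 | 36.5 | 18.4 |
| beta | 4.00 | 54.5 | 5.8 |
| alpha | 0.833 | 19.9 | 37.4 |
| alpha | 2.00 | 45.5 | 19.6 |
| alpha | 4.00 | 64.2 | 8.6 |
| alpha | 6.00 | 70.9 | 4.8 |
| zeta | 0.500 | 6.7 | 32.0 |
| zeta | 1.04 | 19.2 | 18.9 |
| zeta | 2.50 | 34.7 | 5.1 |
| zeta | 6.00 | 40.1 | 0 |

(scatter of a reading: 0.5 percentage points)



- the flask that comes out highest in amount of Q, in percent of the E charged, or "all alike" when all lie within 1.5 percentage points (amber / blue / violet / all alike)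
- Q at the end, in percent of the E charged, amber
- Q at the end, in percent of the E charged, blue
- Q at the end, in percent of the E charged, violet

Amber is beta's recipe carried on to 6.0 d. Beta's Q has risen at each reading, so its 54.5 % at 4.00 d is my first bound from below. To go further, I divide the rise of Q between beta's last two readings by the fall of E and get 1.43. I call this the late gain: points of Q won per point of E gone between two late readings.

Alpha's last stretch gives 1.76 and zeta's gives 1.06, so in these readings the gain is lower at zeta's higher [D], and beta lies between them. Spending beta's remaining E at alpha's gain gives a first upper bound: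

Q ≤ 64.7 %

To tighten this, I replace E's curve by a mean decay. Beta's last stretch gives 0.495 d⁻¹, by which I reckon E in amber at 2.15 %. Alpha's last stretch is slower, at 0.292 d⁻¹, by which I reckon 3.24 %. Pairing the fast decay with alpha's gain and the slow decay with zeta's gives my bracket for amber:

upper: 60.9 %

lower: 57.2 %

The forecast names amber, with 58.5 % for amber and 55 % for blue and 55 % for violet, holding that “feeding leaves the ultimate yield unchanged”. Its amber figure stands inside my bracket.

The flasks give 58.7 % for amber, the highest and inside the bracket, then 56.7 % for violet and 52.1 % for blue.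

    E ⇌ G (K = 1.01, k = 0.0913 h⁻¹)
    X → L (k = 0.0600 h⁻¹)
    G + L → Q (k = 0.558 L mol⁻¹ h⁻¹)
    2 L → J (k = 0.0226 L mol⁻¹ h⁻¹)
    E + D → Z (k = 0.515 L mol⁻¹ h⁻¹)

In blue at 1.90 d, G falls back 3.2 times faster than it goes on, and the exchange of E and G relaxes with a half-life of 0.159 d, shorter than the 0.32 d of E's forward step alone. Amber's late gain from 3.00 d to its end is 1.42. Blue's, from its reading at 4.0 d to its end, is 1.54.

The earlier runs and the new flask were generated by integration from invented constants, noise included.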